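## Retrosynthetic overview

1. The target comes from a 2-hydroxy-2-(benzoyloxymethyl)cyclohex-5-enone diacetate by hydroxyl-directed 1,2-reduction of the ketone. This sets the last carbinol trans to the tertiary OH.
2. That enone comes from a saturated β-silyloxy ketone triol by acetylation of the cis-diol and E1cB loss of silanol. The cis-diol comes from OsO4 dihydroxylation anti to both allylic oxygens.
3. The six-membered ring is made once, by an α-ketol ring expansion: the ring alkenyl carbon of a 1-acylcyclopent-2-en-1-ol shifts from the carbinol carbon to the side-chain ketone. This also relays the silyloxy stereocentre to the quaternary carbinol.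
4. The acyl carbinol comes from an enantiopure 4-silyloxycyclopentenone and α-lithiated ethyl vinyl ether (added anti to OTBS), followed by α'-benzoyloxylation of the methyl ketone.
5. Ring order: the only carbocycle is bought as a cyclopentene and enlarged once; no other ring is formed.

Assumption: compound 1 is bought as the enantiopure TBS ether (a catalogue compound); the silyl group is a protecting group that leaves in step 5.

## Route

**Step 1**
Reactants: 1 (S)-4-(tert-butyldimethylsilyloxy)cyclopent-2-en-1-one; 2 ethyl vinyl ether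
Product: 5 1-[(1R,4S)-4-(tert-butyldimethylsilyloxy)-1-hydroxycyclopent-2-en-1-yl]ethan-1-one, via 1-ethoxyvinyllithium 3 (not isolated), via enol ether carbinol 4 (not isolated)
Conditions: 2 (1.5 equiv), t-BuLi (1.4 equiv), THF, −78 to 0 °C; then 1, −78 °C; then 0.5 M aq HCl, THF, 0 °C
Reagents that add atoms: water, O
Why: α-Lithiated ethyl vinyl ether (an acetyl anion equivalent) adds 1,2 to the enone carbonyl from the face opposite the C4 silyloxy group, so the new tertiary hydroxyl (C1, R) is cis to OTBS, and dilute acid then hydrolyses the enol ether to the methyl ketone without cleaving the TBS ether (organolithium 1,2-addition followed by enol ether hydrolysis).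

**Step 2**
Reactants: 5 1-[(1R,4S)-4-(tert-butyldimethylsilyloxy)-1-hydroxycyclopent-2-en-1-yl]ethan-1-one
Product: 6 2-[(1R,4S)-4-(tert-butyldimethylsilyloxy)-1-hydroxycyclopent-2-en-1-yl]-2-oxoethyl benzoate
Conditions: MeNH(OBz)·HCl (1.5 equiv), DMSO, 40 °C
Reagents that add atoms: N-methyl-O-benzoylhydroxylamine hydrochloride, CNOC(=O)c1ccccc1.Cl
Why: The ketone condenses with the hydroxylamine to an N-benzoyloxy enamine that can only form toward the methyl group (the other α-carbon is quaternary), and its [3,3] shift followed by iminium hydrolysis puts the benzoate on that carbon (α-acyloxylation of ketones with N-alkyl-O-acylhydroxylamines); no stereocentre is formed or touched.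

**Step 3**
Reactants: 6 2-[(1R,4S)-4-(tert-butyldimethylsilyloxy)-1-hydroxycyclopent-2-en-1-yl]-2-oxoethyl benzoate
Product: 7 [(1R,4S)-4-(tert-butyldimethylsilyloxy)-1-hydroxy-6-oxocyclohex-2-en-1-yl]methyl benzoate
Conditions: Sc(OTf)3 (10 mol %), 2,6-di-tert-butylpyridine (20 mol %), 4 Å MS, CH2Cl2, −20 °C to rt
Reagents that add atoms: none
Why: Proposed new method: Sc(OTf)3 (trivalent scandium) holds the tertiary hydroxyl and the ketone oxygen in a five-membered chelate (O=C–C–O syn-periplanar), and the ring alkenyl carbon, which should migrate better through π-participation than the CH2 next to the silyloxy carbon, shifts with its electron pair to the activated ketone carbon on the face it already occupies while the carbinol carbon becomes the ring ketone, so the six-membered ring forms with release of cyclopentene strain and the new tertiary hydroxyl stays on the face of the old one, cis to OTBS (1R); the closest known reaction type is the Lewis-acid-catalysed α-ketol (acyloin) ring expansion of 1-acylcycloalkanols, which has not been shown with selective alkenyl migration and stereo-relay on an α'-acyloxy cyclopentenyl ketol.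

**Step 4**
Reactants: 7 [(1R,4S)-4-(tert-butyldimethylsilyloxy)-1-hydroxy-6-oxocyclohex-2-en-1-yl]methyl benzoate
Product: 8 [(1S,2R,3S,4S)-4-(tert-butyldimethylsilyloxy)-1,2,3-trihydroxy-6-oxocyclohexyl]methyl benzoate
Conditions: OsO4 (2 mol %), NMO (1.5 equiv), citric acid (0.75 equiv), t-BuOH/H2O 1:1, 0 °C to rt
Reagents that add atoms: N-methylmorpholine N-oxide, C[N+]1([O-])CCOCC1; water, O (both oxygens are passed on through catalytic OsO4, O=[Os](=O)(=O)=O)
Why: In the half-chair with the CH2OBz group pseudo-equatorial the tertiary OH is pseudo-axial on the same face as OTBS, so OsO4 adds to the opposite face (Upjohn dihydroxylation, anti to allylic oxygen as in Kishi's rule), which sets both new carbinols (2R,3S) trans to the tertiary OH.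

**Step 5**
Reactants: 8 [(1S,2R,3S,4S)-4-(tert-butyldimethylsilyloxy)-1,2,3-trihydroxy-6-oxocyclohexyl]methyl benzoate
Product: 10 [(1S,5R,6R)-5,6-diacetoxy-1-hydroxy-2-oxocyclohex-3-en-1-yl]methyl benzoate, via silyloxy diacetate 9 (not isolated)
Conditions: Ac2O (2.3 equiv), pyridine, DMAP (5 mol %), CH2Cl2, 0 °C; then DBU (1.5 equiv), 0 °C
Reagents that add atoms: acetic anhydride, CC(=O)OC(C)=O
Why: Only the two secondary hydroxyls are acylated (the tertiary α-ketol hydroxyl is too hindered), and DBU then removes a proton α to the ketone so that the β-silanolate leaves (E1cB elimination), which unmasks the enone and erases the relay stereocentre by design while the other three stereocentres are untouched.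

**Step 6**
Reactants: 10 [(1S,5R,6R)-5,6-diacetoxy-1-hydroxy-2-oxocyclohex-3-en-1-yl]methyl benzoate
Product: 11 [(1R,2S,5R,6R)-5,6-diacetoxy-1,2-dihydroxycyclohex-3-en-1-yl]methyl benzoate (CNP0130780.2)
Conditions: Me4NBH(OAc)3 (4 equiv), MeCN/AcOH 1:1, −30 to 0 °C
Reagents that add atoms: none
Why: The tertiary hydroxyl exchanges onto boron and the bound hydride is delivered intramolecularly to the neighbouring enone carbonyl on the face of that hydroxyl (hydroxyl-directed triacetoxyborohydride reduction of the Saksena–Evans type), which gives the new carbinol trans to the tertiary OH (2S) by 1,2-reduction only, and the acidic medium leaves the acetates and the benzoate in place.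

## Compound list

1 | (S)-4-(tert-butyldimethylsilyloxy)cyclopent-2-en-1-one | O=C1C=C[C@@H](O[Si](C)(C)C(C)(C)C)C1 | starting material
2 | ethyl vinyl ether | C=COCC | starting material
3 | 1-ethoxyvinyllithium | [Li]C(=C)OCC | intermediate
4 | (1R,4S)-4-(tert-butyldimethylsilyloxy)-1-(1-ethoxyvinyl)cyclopent-2-en-1-ol (OH cis to OTBS) | CCOC(=C)[C@]1(O)C=C[C@@H](O[Si](C)(C)C(C)(C)C)C1 | intermediate
5 | 1-[(1R,4S)-4-(tert-butyldimethylsilyloxy)-1-hydroxycyclopent-2-en-1-yl]ethan-1-one (OH cis to OTBS) | CC(=O)[C@]1(O)C=C[C@@H](O[Si](C)(C)C(C)(C)C)C1 | intermediate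
6 | 2-[(1R,4S)-4-(tert-butyldimethylsilyloxy)-1-hydroxycyclopent-2-en-1-yl]-2-oxoethyl benzoate | O=C(COC(=O)c1ccccc1)[C@]1(O)C=C[C@@H](O[Si](C)(C)C(C)(C)C)C1 | intermediate
7 | [(1R,4S)-4-(tert-butyldimethylsilyloxy)-1-hydroxy-6-oxocyclohex-2-en-1-yl]methyl benzoate (tertiary OH cis to OTBS) | O[C@@]1(COC(=O)c2ccccc2)C=C[C@@H](O[Si](C)(C)C(C)(C)C)CC1=O | intermediate
8 | [(1S,2R,3S,4S)-4-(tert-butyldimethylsilyloxy)-1,2,3-trihydroxy-6-oxocyclohexyl]methyl benzoate (2,3-diol cis, trans to tertiary OH and to OTBS) | O[C@@]1(COC(=O)c2ccccc2)[C@H](O)[C@H](O)[C@@H](O[Si](C)(C)C(C)(C)C)CC1=O | intermediate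
9 | [(1S,2R,3S,4S)-2,3-diacetoxy-4-(tert-butyldimethylsilyloxy)-1-hydroxy-6-oxocyclohexyl]methyl benzoate | O[C@@]1(COC(=O)c2ccccc2)[C@H](OC(C)=O)[C@H](OC(C)=O)[C@@H](O[Si](C)(C)C(C)(C)C)CC1=O | intermediate
10 | [(1S,5R,6R)-5,6-diacetoxy-1-hydroxy-2-oxocyclohex-3-en-1-yl]methyl benzoate | O[C@@]1(COC(=O)c2ccccc2)[C@H](OC(C)=O)[C@H](OC(C)=O)C=CC1=O | intermediate
11 | [(1R,2S,5R,6R)-5,6-diacetoxy-1,2-dihydroxycyclohex-3-en-1-yl]methyl benzoate | CC(=O)O[C@@H]1[C@H](OC(C)=O)C=C[C@H](O)[C@]1(O)COC(=O)c1ccccc1 | target

## Step count and risks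

Total steps: 6. Longest linear sequence: 6 (1 → 5 → 6 → 7 → 8 → 10 → 11).

**Step 3 (the proposed new method).** The risks are migration of the ring CH2 instead of the alkenyl carbon (which would give the conjugated enone isomer), chelation through the ester oxygen that opens the hydroxyl–ketone chelate and erodes the C1 configuration, and Lewis-acid loss of silanol. The fallback uses only known reaction types, sets out from 5 and comes back at 7. Compound 5 is bis-silylated (TMSOTf, Et3N, CH2Cl2, −78 °C) to the bis-silyl enol ether F1. F1 is oxidised (mCPBA, NaHCO3, CH2Cl2, 0 °C; then citric acid, MeOH; Rubottom oxidation) to the α,α'-dihydroxy ketone F2. F2 carries no ester and undergoes the classical stoichiometric Lewis-acid α-ketol ring enlargement (BF3·OEt2, CH2Cl2, −40 to 0 °C, as used for D-homoannulation of 17,21-dihydroxy-20-oxo steroids) to the ring-expanded diol F3. Selective benzoylation of the primary hydroxyl (BzCl, 2,4,6-collidine, CH2Cl2, −20 °C) then gives 7. The approach changes from a catalytic shift of the benzoate to a benzoate-free, stoichiometrically templated shift with the ester put on last; it does not by itself remove the alkenyl-versus-alkyl question.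

**Step 2.** The ketone is flanked by a quaternary carbinol, so condensation with the hydroxylamine salt may be slow, and the acidic medium may attack the silyl ether or the tertiary allylic alcohol. The fallback sets out from 5 and comes back at 6. The methyl ketone is brominated through its enol (PhNMe3Br3, THF, 0 °C) to the bromomethyl ketone F4, and the bromide is displaced by benzoate (PhCO2Cs, DMF, rt) to give 6. This replaces the rearrangement-based oxygen transfer by halogenation and carboxylate substitution.

**Step 5.** DBU may also remove the γ-proton of the new enone and expel the neighbouring acetate (giving a dienone), or silanolate loss may be slow. The fallback sets out from 8 and comes back at 10. Compound 8 is acetylated as before and 9 is isolated. The silyl ether is cleaved (HF·pyridine, THF, 0 °C) to the β-hydroxy ketone F5. F5 is mesylated (MsCl, Et3N, CH2Cl2, −20 to 0 °C) to the mesylate F6, which eliminates in the same flask under the mild amine base to give 10. This replaces direct silanolate expulsion by a two-stage activation of the leaving group.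

## Further compounds

F1 | step 3 | (1R,4S)-4-(tert-butyldimethylsilyloxy)-1-(trimethylsilyloxy)-1-[1-(trimethylsilyloxy)vinyl]cyclopent-2-ene | C=C(O[Si](C)(C)C)[C@]1(O[Si](C)(C)C)C=C[C@@H](O[Si](C)(C)C(C)(C)C)C1
F2 | step 3 | 2-hydroxy-1-[(1R,4S)-4-(tert-butyldimethylsilyloxy)-1-hydroxycyclopent-2-en-1-yl]ethan-1-one | O=C(CO)[C@]1(O)C=C[C@@H](O[Si](C)(C)C(C)(C)C)C1
F3 | step 3 | (2R,5S)-5-(tert-butyldimethylsilyloxy)-2-hydroxy-2-(hydroxymethyl)cyclohex-3-en-1-one | O[C@@]1(CO)C=C[C@@H](O[Si](C)(C)C(C)(C)C)CC1=O
F4 | step 2 | 2-bromo-1-[(1R,4S)-4-(tert-butyldimethylsilyloxy)-1-hydroxycyclopent-2-en-1-yl]ethan-1-one | O=C(CBr)[C@]1(O)C=C[C@@H](O[Si](C)(C)C(C)(C)C)C1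
F5 | step 5 | [(1S,2R,3R,4S)-2,3-diacetoxy-1,4-dihydroxy-6-oxocyclohexyl]methyl benzoate | O[C@@]1(COC(=O)c2ccccc2)[C@H](OC(C)=O)[C@H](OC(C)=O)[C@@H](O)CC1=O
F6 | step 5 | [(1S,2R,3S,4S)-2,3-diacetoxy-1-hydroxy-4-(methanesulfonyloxy)-6-oxocyclohexyl]methyl benzoate | O[C@@]1(COC(=O)c2ccccc2)[C@H](OC(C)=O)[C@H](OC(C)=O)[C@@H](OS(C)(=O)=O)CC1=O
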